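The earlier runs and the new flask stem from a simulated flask with made-up constants; the scatter is artificial.

Take the slope of the first reading, not the partner charge, as the thing to watch in the theta run. You asked for a quick number for its share of starting material at 11 min; this is what we have.

| flask | starting material | partner | time |
|---|---|---|---|
| eta | 0.120 M | 0.240 M |  |
| epsilon | 0.240 M | 0.240 M |  |
| theta | 0.780 M | 0.240 M | 11 min |

| run | time / min | [starting material] / M |
|---|---|---|
| eta run | 1.6 | 0.1106 |
| eta run | 3.1 | 0.1006 |
| eta run | 4.7 | 0.0824 |
| eta run | 6.3 | 0.0507 |
| eta run | 7.9 | 0.0246 |
| eta run | 9.4 | 0.0106 |
| eta run | 11 | 0.0025 |
| epsilon run | 1.6 | 0.2206 |
| epsilon run | 3.1 | 0.1606 |
| epsilon run | 4.7 | 0.0611 |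
| epsilon run | 6.3 | 0.0222 |
| epsilon run | 7.9 | 0.0092 |
| epsilon run | 9.4 | 0.0071 |
| epsilon run | 11 | 0.0018 |

(each reading ± 0.001 M)

* order of the initial rate in [starting material], near the charge of the eta run, the rate being that where two percent of its starting material are target (one fixed amount of target, the same in the runs compared)
* starting material in the theta run at 11 min, as a share of the starting material charged
* which of these the readings show (two substrates go astray together / the product speeds the reaction / the substrate pairs with itself / the two partners rest in a complex / the second partner is lost by itself)

- Overall: starting material + partner -> target.
- Constant volume, constant temperature.
- "The second partner" is partner.
- An order is taken over about fifteen percent of the charge, up and down.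

Both curves start slowly and then steepen. Up to the first reading, c(starting material) falls at 0.0510 /min in the eta run and at 0.0527 /min in the epsilon run, so doubling the charge leaves this first-order constant about the same. Their mean, 0.0518 /min, I call the background constant, the fraction of the starting material leaving per minute before target has built up. My bet is that this background uses no partner.

Your forecast gives order 1, the product speeds the reaction, and 69% left, on the ground “In theta, partner is limiting.” A power-law fit gives the same share. I keep your order and your verdict, but not your share.

I solve the two ends and join them. If the partner charge is spent at once and the background then acts on the rest, the share is 39.1%; if it is spent at the very end, the share is 25.8%. The epsilon run was falling fast by 3.1 min, and the theta run carries 3.25 times the starting material of the epsilon run with the same partner charge, so as my own estimate I place the partner's use at that time, which gives 36.1%.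

The simulation gives 40.5%, order 1.1, and the product speeds the reaction; the share is 4.4 percentage points above my figure.

    starting material → intermediate (0.04644 /min)
    intermediate + partner → target (0.2010 /M/min)
    intermediate → side product (0.7440 /min)
    starting material + partner + target → 2 target (42.48 /M²/min)

In the theta run, starting material went to intermediate from the start, and the intermediate went to side product faster than to target even at the full partner charge, while the step that needs both target and partner ran as long as partner was there. In the eta run, the background constant times the charge gives 0.006220 M/min, which is 2.23 times the 0.0028 M/min of target forming where two percent have turned. By 11 min the theta run has lost 0.464 M, which is 0.224 M beyond its partner charge, and for the 0.316 M left the background constant puts the fall at 0.0164 M/min.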